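At 19 min the elm run reads 0.0353 M of target, having gained 0.001600 M over the last 5.00 min, although 0.0447 M of its starting material has not become target. The cedar run, with half the free catalyst, levels off at 0.0203 M. So we read these two flasks as stopping with their catalyst, and ask how late a reading must be to count as the end.

| setting | elm | birch | cedar | larch | alder |
|---|---|---|---|---|---|
| starting material | 0.0800 M | 0.0800 M | 0.0800 M | 0.0400 M | 0.0400 M |
| coupling partner | 0.160 M | 0.480 M | 0.160 M | 0.160 M | 0.120 M |
| free catalyst | 0.00800 M | 0.00800 M | 0.00400 M | 0.00800 M | 0.00800 M |
| time |  |  |  |  | 19 min |

| run | time / min | [target] / M |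
|---|---|---|
| elm run | 1.1 | 0.0077 |
| elm run | 3.3 | 0.0187 |
| elm run | 6.3 | 0.0263 |
| elm run | 9.9 | 0.0313 |
| elm run | 14 | 0.0337 |
| elm run | 19 | 0.0353 |
| birch run | 1.1 | 0.0155 |
| birch run | 3.3 | 0.0394 |
| birch run | 6.3 | 0.0563 |
| birch run | 9.9 | 0.0671 |
| birch run | 14 | 0.0714 |
| birch run | 19 | 0.0728 |
| cedar run | 1.1 | 0.0031 |
| cedar run | 3.3 | 0.0107 |
| cedar run | 6.3 | 0.0150 |
| cedar run | 9.9 | 0.0184 |
| cedar run | 14 | 0.0195 |
| cedar run | 19 | 0.0203 |
| larch run | 1.1 | 0.0049 |
| larch run | 3.3 | 0.0135 |
| larch run | 6.3 | 0.0166 |
| larch run | 9.9 | 0.0212 |
| larch run | 14 | 0.0234 |
| larch run | 19 | 0.0228 |

(scatter of a reading: 8 × 10⁻⁴ M)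

- how the opening rate goes with [starting material] round the charge of the elm run: the exponent of the rate at two percent of starting material gone to target (one fixed amount of target, the same in the runs compared)
- how the opening rate goes with [coupling partner] round the charge of the elm run: the exponent of the rate at two percent of starting material gone to target
- target in the alder run at 19 min, as a share of the starting material charged

- Overall: starting material + coupling partner -> target, with free catalyst as catalyst.
- Constant volume, constant temperature.
- A reading of a species includes what of it is bound.
- "The second partner" is coupling partner.
- An order is taken over about fifteen percent of the charge, up and down.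

Our bench rule is that the gap between a reading and the last reading shrinks by a constant factor per minute. In elm that gap is 0.01660 M at 3.3 min and 0.004000 M at 9.9 min. Dividing the time between them by the logarithm of their ratio gives 4.64 min, and this time, in which the gap shrinks by a factor of e, is the working life of the flask. It is a reading, since the smaller gap is 5.00 times the scatter.

The rule has a border, found by dividing the last reading by the charge. Elm stands at 44.1%, but birch stands at 91.0% of its starting material, the limiting reagent there at 0.0800 M against 0.480 M of coupling partner. The same arithmetic on birch gives 3.73 min, shorter than elm's, and this too is a reading; at such a share of the charge we no longer take the gap as a measure of the catalyst by itself.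

For alder we take proportionality, exponent 1, as the zero of the scale. Tripling the coupling partner from elm to birch raises the 3.3 min reading by a factor of 2.11, an exponent of 0.678, below that zero. Alder is larch with less coupling partner, and larch's last two readings average 0.02310 M. Scaling that level gives us 0.01900 M, or 47.5% of alder's charge.

The forecast gives 0.5 (0.3 to 0.7) for the order in starting material, 0.8 (0.6 to 0.95) for the order in coupling partner and 48% (44% to 53%) for target in alder at 19 min, on the ground that “So the catalyst dies roughly first-order, and rate is about first order in catalyst.”

The flask gives 0.39 for the order in starting material, 0.83 for the order in coupling partner and 46.1% in alder at 19 min, so the forecast parts from it on the order in starting material, standing higher.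

    free catalyst + starting material ⇌ catalyst-substrate complex, settled at all times (14.40 M⁻¹)
    catalyst-substrate complex + coupling partner ⇌ ternary complex, settled at all times (9.030 M⁻¹)
    ternary complex → target + free catalyst (4.428 min⁻¹)
    2 starting material ⇌ idle substrate dimer, settled at all times (111.0 M⁻¹)
    free catalyst → spent catalyst (0.2526 min⁻¹)

Alder stands at 46.1% at 19 min because free catalyst passes into spent catalyst and starting material pairs to idle substrate dimer: the same run gives 96.1% without the first and 80.4% without the second. Its 19 min are 4.09 of the working lives read from elm, which by the bench rule leaves 1.67% of the gap open. Birch, reckoned from elm's working life and birch's last reading, should reach 0.0200 M of target at 1.49 min, and the flask takes 1.43 min.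

The earlier runs and the new flask come from a simulation with constants of no real substance.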